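**Strategy.** The upper flavan unit is disconnected at the two bonds that tie ring A to ring C, O1–C8a and C4–C4a. Because C8a and C4a are adjacent ring A carbons (the C7 oxygen meta to C8a, para to C4a), ring A is introduced as a 4-benzyloxy-2-fluorophenyl Grignard reagent. In one pot its C–Mg carbon adds to the aldehyde (future C4) of an Evans syn-glycolate aldol fragment and the C2 alkoxide then displaces fluoride, closing ring C with the 2,3-cis relationship already in place. The resulting C4 carbinol is later ionised and captured, trans to O3, by C6 of benzylated (−)-fisetinidol; hydrogenolysis ends the route.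

Key step: step 5

Remark: (−)-fisetinidol, the (2R,3S) 2,3-trans flavan-3-ol, is taken as a purchasable natural product. The C4 epimers formed in step 5 are carried on together because C4 is ionised in step 7.

Step 1
Reactants: 1 (R)-4-benzyloxazolidin-2-one; 2 (benzyloxy)acetyl chloride
Product: 4 (R)-4-benzyl-3-[(benzyloxy)acetyl]oxazolidin-2-one, via N-lithio oxazolidinone 3 (not isolated)
Conditions: n-BuLi, THF, −78 °C; then 2, −78 → 0 °C
Reagents that add atoms: none
Why: N-acylation of a lithiated oxazolidinone by an acid chloride is the standard loading of an Evans auxiliary; it forms no stereocentre and leaves the auxiliary centre untouched.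

Step 2
Reactants: 4 (R)-4-benzyl-3-[(benzyloxy)acetyl]oxazolidin-2-one; 5 3,4-bis(benzyloxy)benzaldehyde
Product: 7 (R)-4-benzyl-3-[(2R,3S)-2-(benzyloxy)-3-[3,4-bis(benzyloxy)phenyl]-3-hydroxypropanoyl]oxazolidin-2-one, via Z-dibutylboron enolate 6 (not isolated)
Conditions: Bu2BOTf, i-Pr2NEt, CH2Cl2, −78 → 0 °C; 5, −78 → 0 °C; then pH 7 buffer, MeOH, H2O2, 0 °C
Reagents that add atoms: none
Why: Evans syn aldol, in which the Z-boron enolate reacts through a closed chair transition state with one enolate face shielded by the benzyl group of the (R)-auxiliary, which should set both new centres as the (2R,3S) syn glycolate adduct (future C3 and C2 of the upper flavan).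

Step 3
Reactants: 7 the syn aldol adduct
Product: 8 (2R,3S)-2-(benzyloxy)-3-[3,4-bis(benzyloxy)phenyl]-3-hydroxy-N-methoxy-N-methylpropanamide
Conditions: MeNHOMe·HCl, AlMe3, CH2Cl2, −20 → 0 °C; aqueous potassium sodium tartrate work-up
Reagents that add atoms: N,O-dimethylhydroxylamine hydrochloride, CNOC.Cl
Why: Aluminium-amide transamination to the Weinreb amide is assisted by the free β-hydroxyl and should release the auxiliary without touching either stereocentre.

Step 4
Reactants: 8 the Weinreb amide
Product: 9 (2R,3S)-2-(benzyloxy)-3-[3,4-bis(benzyloxy)phenyl]-3-hydroxypropanal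
Conditions: i-Bu2AlH (2.5 equiv), THF, −78 °C; aqueous potassium sodium tartrate; used crude at once
Reagents that add atoms: none
Why: Hydride reduction of a Weinreb amide stops at the chelated tetrahedral aluminate, which should release the aldehyde only on work-up, so no stereocentre is formed and immediate use limits α-epimerisation.

Step 5
Reactants: 9 (2R,3S)-2-(benzyloxy)-3-[3,4-bis(benzyloxy)phenyl]-3-hydroxypropanal; 10 4-(benzyloxy)-1-bromo-2-fluorobenzene
Product: 13 (2S,3S,4R)-3,7-bis(benzyloxy)-2-[3,4-bis(benzyloxy)phenyl]chroman-4-ol (2,3-cis; drawn as the expected major C4 epimer), via aryl Grignard reagent 11 (not isolated), via fluoroaryl diol dialkoxide 12 (not isolated)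
Conditions: 10, Mg turnings, LiCl, THF, 0 °C (2.2 equiv of 11); 9, THF, −78 → 0 °C; then KOt-Bu, DMSO, 70 °C, one pot
Reagents that add atoms: none
Why: The Grignard reagent 11 (made and kept at or below 0 °C so that it does not lose fluoride to an aryne; two equivalents, the first consumed by the free hydroxyl) adds to the aldehyde carbon of 9 to forge C4–C4a, and after exchange to the potassium alkoxide in DMSO the C2 oxygen attacks the fluorine-bearing carbon ortho to the new benzylic centre and expels fluoride through a Meisenheimer-type adduct (intramolecular SNAr, or an elimination–addition that leads to the same carbon) to forge O1–C8a. The closest known reaction types are Grignard addition to α-alkoxy aldehydes and the base-mediated cyclisation of 3-(2-fluoroaryl)propanols to chromans. Ring C closes in the second event as a six-membered ring by attack of oxygen on the sp2 carbon C8a (formally 6-exo-trig with respect to the C8a–C8 bond). C2 and C3 come unchanged from the aldol (the C2–O bond is never broken, so the syn aldol becomes the 2,3-cis ring), while the new C4 carbinol is set by Cram-chelate addition to the α-benzyloxy aldehyde (3,4-trans expected to predominate) and is of no consequence because C4 is ionised in step 7. The step needs regioselectivity on ring A, which is fixed by the positions of bromine and fluorine in 10, and chemoselectivity among the oxygens, which is secured because O3 is benzylated and the C4 alkoxide could only close a four-membered ring.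

Step 6
Reactants: 14 (−)-fisetinidol, (2R,3S)-2-(3,4-dihydroxyphenyl)chroman-3,7-diol
Product: 15 (2R,3S)-7-(benzyloxy)-2-[3,4-bis(benzyloxy)phenyl]chroman-3-ol
Conditions: BnBr (3.3 equiv), K2CO3, DMF, rt
Reagents that add atoms: benzyl bromide, BrCc1ccccc1
Why: Williamson etherification with a weak base should be selective for the three phenols over the secondary C3 alcohol, and no stereocentre is touched.

Step 7
Reactants: 13 the 2,3-cis flavan-4-ol; 15 tri-O-benzylfisetinidol (3 equiv, the excess to be recovered)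
Product: 16 hepta-O-benzyl derivative of the target (benzyl on O3, O7, O3′, O4′ of the upper unit and on O7, O3′, O4′ of the lower unit; upper unit 2,3-cis-3,4-trans, bonded from C4 to C6 of the lower unit)
Conditions: Sc(OTf)3 (10 mol %), 4 Å molecular sieves, CH2Cl2, −20 °C → rt, slow addition of 13
Reagents that add atoms: none
Why: Friedel–Crafts alkylation through the 4-flavanyl cation (stabilised by O1 and the C7 ether), formed by Lewis-acid-assisted loss of the C4 hydroxyl of 13 as water, which the sieves take up; C6 of 15, para to O1 and less hindered than C8, should attack the face anti to the C3 benzyloxy group, setting C4 as 3,4-trans while both C4 epimers of 13 converge.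

Step 8
Reactants: 16 the hepta-O-benzyl dimer
Product: 17 (2S,3S,4R)-2-(3,4-dihydroxyphenyl)-4-[(2R,3S)-2-(3,4-dihydroxyphenyl)-3,7-dihydroxychroman-6-yl]chroman-3,7-diol (target)
Conditions: H2 (1 atm), Pd(OH)2 on carbon, THF/MeOH, rt
Reagents that add atoms: none
Why: Catalytic hydrogenolysis of benzyl ethers should free all seven hydroxyls under neutral conditions while the C4–C6 bond and both pyran rings survive, and no stereocentre is touched.

**Compound list**

1 | (R)-4-benzyloxazolidin-2-one | O=C1N[C@H](Cc2ccccc2)CO1 | starting material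
2 | (benzyloxy)acetyl chloride | O=C(Cl)COCc1ccccc1 | starting material
3 | (R)-4-benzyl-3-lithiooxazolidin-2-one (not isolated) | [Li]N1C(=O)OC[C@H]1Cc1ccccc1 | intermediate
4 | (R)-4-benzyl-3-[(benzyloxy)acetyl]oxazolidin-2-one | O=C(COCc1ccccc1)N1C(=O)OC[C@H]1Cc1ccccc1 | intermediate
5 | 3,4-bis(benzyloxy)benzaldehyde | O=Cc1ccc(OCc2ccccc2)c(OCc2ccccc2)c1 | starting material
6 | Z-dibutylboron enolate of 4 (not isolated) | CCCCB(CCCC)O/C(=C\OCc1ccccc1)N1C(=O)OC[C@H]1Cc1ccccc1 | intermediate
7 | (R)-4-benzyl-3-[(2R,3S)-2-(benzyloxy)-3-[3,4-bis(benzyloxy)phenyl]-3-hydroxypropanoyl]oxazolidin-2-one | O[C@@H](c1ccc(OCc2ccccc2)c(OCc2ccccc2)c1)[C@@H](OCc1ccccc1)C(=O)N1C(=O)OC[C@H]1Cc1ccccc1 | intermediate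
8 | (2R,3S)-2-(benzyloxy)-3-[3,4-bis(benzyloxy)phenyl]-3-hydroxy-N-methoxy-N-methylpropanamide | O[C@@H](c1ccc(OCc2ccccc2)c(OCc2ccccc2)c1)[C@@H](OCc1ccccc1)C(=O)N(C)OC | intermediate
9 | (2R,3S)-2-(benzyloxy)-3-[3,4-bis(benzyloxy)phenyl]-3-hydroxypropanal | O[C@@H](c1ccc(OCc2ccccc2)c(OCc2ccccc2)c1)[C@@H](OCc1ccccc1)C=O | intermediate
10 | 4-(benzyloxy)-1-bromo-2-fluorobenzene | Brc1ccc(OCc2ccccc2)cc1F | starting material
11 | [4-(benzyloxy)-2-fluorophenyl]magnesium bromide (not isolated) | Fc1cc(OCc2ccccc2)ccc1[Mg]Br | intermediate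
12 | (1R,2R,3S)-2-(benzyloxy)-1-[4-(benzyloxy)-2-fluorophenyl]-3-[3,4-bis(benzyloxy)phenyl]propane-1,3-diol, present in the flask as its dialkoxide (not isolated; expected major C1 epimer) | O[C@@H](c1ccc(OCc2ccccc2)c(OCc2ccccc2)c1)[C@@H](OCc1ccccc1)[C@@H](c1ccc(OCc2ccccc2)cc1F)O | intermediate
13 | (2S,3S,4R)-3,7-bis(benzyloxy)-2-[3,4-bis(benzyloxy)phenyl]chroman-4-ol (2,3-cis; expected major C4 epimer) | C(c1ccccc1)Oc1ccc2c(c1)O[C@@H](c1ccc(OCc3ccccc3)c(OCc3ccccc3)c1)[C@@H](OCc1ccccc1)[C@@H]2O | intermediate
14 | (−)-fisetinidol, (2R,3S)-2-(3,4-dihydroxyphenyl)chroman-3,7-diol | Oc1ccc2c(c1)O[C@H](c1ccc(O)c(O)c1)[C@@H](O)C2 | starting material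
15 | (2R,3S)-7-(benzyloxy)-2-[3,4-bis(benzyloxy)phenyl]chroman-3-ol | C(c1ccccc1)Oc1ccc2c(c1)O[C@H](c1ccc(OCc3ccccc3)c(OCc3ccccc3)c1)[C@@H](O)C2 | intermediate
16 | hepta-O-benzyl derivative of 17 (upper unit 2,3-cis-3,4-trans with O3, O7, O3′, O4′ benzylated; lower unit (2R,3S) with O7, O3′, O4′ benzylated and free 3-OH; C4 to C6 bond) | C(c1ccccc1)Oc1ccc2c(c1)O[C@@H](c1ccc(OCc3ccccc3)c(OCc3ccccc3)c1)[C@@H](OCc1ccccc1)[C@@H]2c1cc2c(cc1OCc1ccccc1)O[C@H](c1ccc(OCc3ccccc3)c(OCc3ccccc3)c1)[C@@H](O)C2 | intermediate
17 | (2S,3S,4R)-2-(3,4-dihydroxyphenyl)-4-[(2R,3S)-2-(3,4-dihydroxyphenyl)-3,7-dihydroxychroman-6-yl]chroman-3,7-diol | Oc1ccc2c(c1)O[C@@H](c1ccc(O)c(O)c1)[C@@H](O)[C@@H]2c1cc2c(cc1O)O[C@H](c1ccc(O)c(O)c1)[C@@H](O)C2 | target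

**Step count and risks**

Total steps: 8. Longest linear sequence: 7 (steps 1, 2, 3, 4, 5, 7, 8); step 6 is a one-step side branch.

The three steps most likely to fail, most risky first:

First, step 5. The hydroxy aldehyde may undergo retro-aldol cleavage or α-epimerisation before the Grignard reagent adds. Fluoride displacement may also be slow on a ring that carries no activating group. The fallback sets out from 8 and comes back at 13. The Weinreb amide 8 is treated with the same Grignard reagent 11 (2.2 equiv, THF, −40 → 0 °C) to give (2R,3S)-2-(benzyloxy)-1-[4-(benzyloxy)-2-fluorophenyl]-3-[3,4-bis(benzyloxy)phenyl]-3-hydroxypropan-1-one F1. The ketone now activates the ortho fluorine, so K2CO3 in DMF at 0 °C to rt should close ring C by SNAr to (2S,3R)-3,7-bis(benzyloxy)-2-[3,4-bis(benzyloxy)phenyl]chroman-4-one F2, the 2,3-cis chromanone. This is reduced at once with NaBH4 (MeOH/THF, −20 °C), before C3 can epimerise, to rejoin the route at 13; either C4 epimer serves.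

Second, step 7. The C4 cation may be captured by ring A of a second molecule of 13 or of the product, leading to oligomers, and attack through C8 of 15 may compete. The fallback sets out from 13 and comes back at 17. C6 of 13, its most nucleophilic position, is capped with bromine (N-bromosuccinimide, CH2Cl2, −20 °C) to give (2S,3S,4R)-3,7-bis(benzyloxy)-2-[3,4-bis(benzyloxy)phenyl]-6-bromochroman-4-ol F3. The same Sc(OTf)3 coupling with 15 then gives the 6-bromo derivative of dimer 16 F4. Its bromine is removed together with the benzyl groups by hydrogenolysis (H2, Pd(OH)2 on carbon, Et3N, THF/MeOH), which delivers 17 directly.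

Third, step 4. Over-reduction to the 1,3-diol may occur, and the unprotected hydroxy aldehyde may suffer retro-aldol cleavage or α-epimerisation during work-up. The fallback sets out from 8 and comes back at 13. The hydroxyl of 8 is silylated (Et3SiCl, imidazole, DMF) to the triethylsilyl ether of 8 F5. Reduction (i-Bu2AlH, THF, −78 °C) gives the configurationally more robust triethylsilyl ether of 9 F6. One equivalent of Grignard reagent 11 then gives the mono-triethylsilyl ether of diol 12 F7. Bu4NF in THF frees diol 12, now isolated, which is cyclised with KOt-Bu in DMSO at 70 °C, as in the second stage of step 5, to give 13.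

**Further compounds**

F1 | step 5 | (2R,3S)-2-(benzyloxy)-1-[4-(benzyloxy)-2-fluorophenyl]-3-[3,4-bis(benzyloxy)phenyl]-3-hydroxypropan-1-one | O[C@@H](c1ccc(OCc2ccccc2)c(OCc2ccccc2)c1)[C@@H](OCc1ccccc1)C(=O)c1ccc(OCc2ccccc2)cc1F
F2 | step 5 | (2S,3R)-3,7-bis(benzyloxy)-2-[3,4-bis(benzyloxy)phenyl]chroman-4-one (2,3-cis) | C(c1ccccc1)Oc1ccc2c(c1)O[C@@H](c1ccc(OCc3ccccc3)c(OCc3ccccc3)c1)[C@@H](OCc1ccccc1)C2=O
F3 | step 7 | (2S,3S,4R)-3,7-bis(benzyloxy)-2-[3,4-bis(benzyloxy)phenyl]-6-bromochroman-4-ol | C(c1ccccc1)Oc1c(Br)cc2c(c1)O[C@@H](c1ccc(OCc3ccccc3)c(OCc3ccccc3)c1)[C@@H](OCc1ccccc1)[C@@H]2O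
F4 | step 7 | 6-bromo derivative (upper unit) of hepta-O-benzyl dimer 16, same configuration as 16 | C(c1ccccc1)Oc1c(Br)cc2c(c1)O[C@@H](c1ccc(OCc3ccccc3)c(OCc3ccccc3)c1)[C@@H](OCc1ccccc1)[C@@H]2c1cc2c(cc1OCc1ccccc1)O[C@H](c1ccc(OCc3ccccc3)c(OCc3ccccc3)c1)[C@@H](O)C2
F5 | step 4 | (2R,3S)-2-(benzyloxy)-3-[3,4-bis(benzyloxy)phenyl]-N-methoxy-N-methyl-3-(triethylsilyloxy)propanamide | CC[Si](CC)(CC)O[C@@H](c1ccc(OCc2ccccc2)c(OCc2ccccc2)c1)[C@@H](OCc1ccccc1)C(=O)N(C)OC
F6 | step 4 | (2R,3S)-2-(benzyloxy)-3-[3,4-bis(benzyloxy)phenyl]-3-(triethylsilyloxy)propanal | CC[Si](CC)(CC)O[C@@H](c1ccc(OCc2ccccc2)c(OCc2ccccc2)c1)[C@@H](OCc1ccccc1)C=O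
F7 | step 4 | mono-triethylsilyl ether of diol 12, silyl on the oxygen of the carbinol that bears the 3,4-bis(benzyloxy)phenyl group | CC[Si](CC)(CC)O[C@@H](c1ccc(OCc2ccccc2)c(OCc2ccccc2)c1)[C@@H](OCc1ccccc1)[C@@H](c1ccc(OCc2ccccc2)cc1F)O
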